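**Plan**
1. Retrosynthesis: the ten-membered ring is cut at C9–C10. C9 is an oxygen-bearing sp3 carbon bonded to sp2 C10 of the ring-cis C1=C10–C14 enal unit, i.e. an allylic carbinol, the retron of an alkenyl-metal/aldehyde addition. Further cuts: C7–C8 (β-hydroxyalkyl-α-methylene lactone → 3-(bromomethyl)butenolide + PMBOCH2CHO), the butenolide bonds C7=C11 and O6–C12 (metathesis, ester), and C1=C10 (Wittig), back to geranyl acetate.
2. Forward: geranyl acetate → chain C6–C5=C4(C15)–C3–C2–C1=C10(I)–C14 → butenolide (first ring) → Barbier coupling (C7–C8, C13 methylene) → C8 ester → Ni/Cr closure of the ten-membered carbocycle (last ring) → C9 acetate, then unmasking of C14=O and CH2OH.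
3. Stereochemistry: C6 by catalytic asymmetric vinylation; C7 relayed from C6 and C8 set in the same Barbier step (C8 then inverted on esterification); C9 from C8 during ring closure; C4=C5 (E) bought with geranyl acetate; C1=C10 from a (Z)-α-iodoenal, transferred with retention.

Key step: step 16

Remark: C-numbers are those of the germacrane skeleton of the target (C6 lactone O–CH, C7 lactone ring CH, C8 ester carbinol, C9 acetate carbinol, C12 lactone C=O, C13 exo-methylene, C14 formyl, C15 methyl). The Barbier addition of step 10 is assumed to follow the closed chair transition state usual for allylzinc reagents, so C8 is formed as the 8α (R) carbinol and is inverted in step 13.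

**Step 1**
Reactants: 1 geranyl acetate
Product: 3 (2E)-3-methyl-6-oxohex-2-en-1-yl acetate, via ozonide 2 (not isolated)
Conditions: O3 (1.0 equiv), CH2Cl2, −78 °C; then PPh3, −78 °C → rt
Reagents that add atoms: ozone, [O-][O+]=O
Why: Ozonolysis with reductive work-up; the distal trisubstituted alkene is more electron-rich than the 2,3-alkene, which the allylic acetate deactivates, so one equivalent of ozone should cleave it selectively.

**Step 2**
Reactants: 3 (2E)-3-methyl-6-oxohex-2-en-1-yl acetate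
Product: 4 (2E,6E)-3-methyl-8-oxoocta-2,6-dien-1-yl acetate
Conditions: Ph3P=CHCHO (1.1 equiv), toluene, 80 °C
Reagents that add atoms: (triphenylphosphoranylidene)acetaldehyde, O=CC=P(c1ccccc1)(c1ccccc1)c1ccccc1
Why: Wittig olefination with a stabilised formyl ylide should give the (E)-enal (C1=C10) and stop after one homologation, because the enal product is less electrophilic than the saturated aldehyde.

**Step 3**
Reactants: 4 (2E,6E)-3-methyl-8-oxoocta-2,6-dien-1-yl acetate
Product: 5 (2E,6Z)-7-iodo-3-methyl-8-oxoocta-2,6-dien-1-yl acetate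
Conditions: I2, DMAP (0.2 equiv), pyridine/CH2Cl2 (1:1), 0 °C → rt, dark
Reagents that add atoms: iodine, II
Why: Amine-mediated α-iodination of an enal (conjugate addition of the amine, iodination of the enolate, E1cB loss of the amine) should give the thermodynamically favoured (Z)-2-iodoenal, with iodine cis to the C2 chain, the position later taken by C9.

**Step 4**
Reactants: 5 (2E,6Z)-7-iodo-3-methyl-8-oxoocta-2,6-dien-1-yl acetate
Product: 6 (2E,6Z)-7-(1,3-dioxolan-2-yl)-7-iodo-3-methylhepta-2,6-dien-1-yl acetate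
Conditions: TMSOCH2CH2OTMS, TMSOTf (5 mol %), CH2Cl2, −78 → −20 °C
Reagents that add atoms: 1,2-bis(trimethylsilyloxy)ethane, C[Si](C)(C)OCCO[Si](C)(C)C
Why: Silyl-triflate-catalysed acetalisation masks C14 at the aldehyde oxidation level at low temperature without moving the double bond or touching the acetate.

**Step 5**
Reactants: 6 (2E,6Z)-7-(1,3-dioxolan-2-yl)-7-iodo-3-methylhepta-2,6-dien-1-yl acetate
Product: 7 (2E,6Z)-7-(1,3-dioxolan-2-yl)-7-iodo-3-methylhepta-2,6-dien-1-ol
Conditions: K2CO3 (0.2 equiv), MeOH, 0 °C → rt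
Reagents that add atoms: none
Why: Base-catalysed transesterification removes the acetate; the acetal and the alkenyl iodide are inert to carbonate in methanol.

**Step 6**
Reactants: 7 (2E,6Z)-7-(1,3-dioxolan-2-yl)-7-iodo-3-methylhepta-2,6-dien-1-ol
Product: 8 (2E,6Z)-7-(1,3-dioxolan-2-yl)-7-iodo-3-methylhepta-2,6-dienal
Conditions: MnO2 (20 equiv), CH2Cl2, rt
Reagents that add atoms: none
Why: MnO2 oxidation is selective for the allylic alcohol and should give the C6 aldehyde without isomerising the (E)-C4=C5 alkene.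

**Step 7**
Reactants: 8 (2E,6Z)-7-(1,3-dioxolan-2-yl)-7-iodo-3-methylhepta-2,6-dienal
Product: 9 (3S,4E,8Z)-9-(1,3-dioxolan-2-yl)-9-iodo-5-methylnona-1,4,8-trien-3-ol
Conditions: Zn(CH=CH2)2 (1.5 equiv, salt-free), (−)-MIB (5 mol %), toluene/hexane, −10 °C; aq. NH4Cl
Reagents that add atoms: divinylzinc, C=C[Zn]C=C
Why: Amino-alcohol-catalysed enantioselective alkenylzinc addition to an enal; the chiral zinc aminoalkoxide directs vinyl transfer to one aldehyde face and should set C6 as the (S)-carbinol, which becomes 6R (6α-O) in the lactone.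

**Step 8**
Reactants: 9 (3S,4E,8Z)-9-(1,3-dioxolan-2-yl)-9-iodo-5-methylnona-1,4,8-trien-3-ol; 10 2-(bromomethyl)prop-2-enoic acid
Product: 11 (3S,4E,8Z)-9-(1,3-dioxolan-2-yl)-9-iodo-5-methylnona-1,4,8-trien-3-yl 2-(bromomethyl)prop-2-enoate
Conditions: DCC, DMAP (5 mol %), CH2Cl2, 0 °C
Reagents that add atoms: none
Why: Steglich esterification acylates the secondary bis-allylic alcohol under near-neutral conditions with retention at C6 and leaves the allylic bromide intact.

**Step 9**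
Reactants: 11 (3S,4E,8Z)-9-(1,3-dioxolan-2-yl)-9-iodo-5-methylnona-1,4,8-trien-3-yl 2-(bromomethyl)prop-2-enoate
Product: 12 (5R)-3-(bromomethyl)-5-[(1E,5Z)-6-(1,3-dioxolan-2-yl)-6-iodo-2-methylhexa-1,5-dien-1-yl]furan-2(5H)-one
Conditions: Grubbs II (5 mol %), toluene (5 mM), 80 °C
Reagents that add atoms: none
Why: Ring-closing metathesis of an allyl α-substituted acrylate; the catalyst loads on the terminal vinyl group and closes the butenolide (C7=C11) onto the acrylate alkene, while the trisubstituted C4=C5 alkene and the iodoalkene are too hindered to react.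

**Step 10**
Reactants: 12 (5R)-3-(bromomethyl)-5-[(1E,5Z)-6-(1,3-dioxolan-2-yl)-6-iodo-2-methylhexa-1,5-dien-1-yl]furan-2(5H)-one; 13 2-[(4-methoxybenzyl)oxy]acetaldehyde
Product: 15 (4R,5R)-5-[(1E,5Z)-6-(1,3-dioxolan-2-yl)-6-iodo-2-methylhexa-1,5-dien-1-yl]-4-[(1R)-1-hydroxy-2-(4-methoxybenzyloxy)ethyl]-3-methylideneoxolan-2-one, via allylzinc bromide 14 (not isolated)
Conditions: Zn dust, THF/sat. aq. NH4Cl (2:1), 0 °C → rt
Reagents that add atoms: none
Why: Zinc-mediated Barbier 2-(alkoxycarbonyl)allylation with allylic transposition through a Zimmerman–Traxler chair; C7 attacks the aldehyde anti to the C6 side chain (6,7-trans lactone), CH2OPMB sits equatorial (8α, 1′R carbinol), and CH2Br becomes the C13 exo-methylene.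

**Step 11**
Reactants: 16 ethyl 2-(hydroxymethyl)prop-2-enoate
Product: 17 ethyl 2-[(tert-butyldimethylsilyloxy)methyl]prop-2-enoate
Conditions: TBSCl, imidazole, CH2Cl2, 0 °C → rt
Reagents that add atoms: tert-butyldimethylsilyl chloride, CC(C)(C)[Si](C)(C)Cl
Why: Standard silylation of a primary alcohol protects the side-chain hydroxyl for the steps up to the final unmasking.

**Step 12**
Reactants: 17 ethyl 2-[(tert-butyldimethylsilyloxy)methyl]prop-2-enoate
Product: 18 2-[(tert-butyldimethylsilyloxy)methyl]prop-2-enoic acid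
Conditions: LiOH, THF/H2O (3:1), 0 °C → rt; then 1 M HCl to pH 3
Reagents that add atoms: lithium hydroxide, [Li+].[OH-]
Why: Saponification of the ethyl ester; the primary TBS ether is stable to aqueous LiOH.

**Step 13**
Reactants: 15 (4R,5R)-5-[(1E,5Z)-6-(1,3-dioxolan-2-yl)-6-iodo-2-methylhexa-1,5-dien-1-yl]-4-[(1R)-1-hydroxy-2-(4-methoxybenzyloxy)ethyl]-3-methylideneoxolan-2-one; 18 2-[(tert-butyldimethylsilyloxy)methyl]prop-2-enoic acid
Product: 19 (1S)-1-[(2R,3S)-2-[(1E,5Z)-6-(1,3-dioxolan-2-yl)-6-iodo-2-methylhexa-1,5-dien-1-yl]-4-methylidene-5-oxooxolan-3-yl]-2-(4-methoxybenzyloxy)ethyl 2-[(tert-butyldimethylsilyloxy)methyl]prop-2-enoate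
Conditions: PPh3, DIAD, toluene, 0 °C → rt
Reagents that add atoms: none
Why: Mitsunobu esterification; the carboxylate displaces the C8 oxyphosphonium by SN2, which installs the side-chain ester and inverts C8 to the required 8β (8S) configuration under neutral conditions tolerated by both Michael acceptors.

**Step 14**
Reactants: 19 (1S)-1-[(2R,3S)-2-[(1E,5Z)-6-(1,3-dioxolan-2-yl)-6-iodo-2-methylhexa-1,5-dien-1-yl]-4-methylidene-5-oxooxolan-3-yl]-2-(4-methoxybenzyloxy)ethyl 2-[(tert-butyldimethylsilyloxy)methyl]prop-2-enoate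
Product: 20 (1S)-1-[(2R,3S)-2-[(1E,5Z)-6-(1,3-dioxolan-2-yl)-6-iodo-2-methylhexa-1,5-dien-1-yl]-4-methylidene-5-oxooxolan-3-yl]-2-hydroxyethyl 2-[(tert-butyldimethylsilyloxy)methyl]prop-2-enoate
Conditions: DDQ, CH2Cl2/pH 7 buffer (10:1), 0 °C; crude product used at once
Reagents that add atoms: none
Why: Oxidative PMB ether cleavage with DDQ frees the C9 primary alcohol under neutral conditions, which should suppress acyl migration from O8 to O9.

**Step 15**
Reactants: 20 (1S)-1-[(2R,3S)-2-[(1E,5Z)-6-(1,3-dioxolan-2-yl)-6-iodo-2-methylhexa-1,5-dien-1-yl]-4-methylidene-5-oxooxolan-3-yl]-2-hydroxyethyl 2-[(tert-butyldimethylsilyloxy)methyl]prop-2-enoate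
Product: 21 (1S)-1-[(2R,3S)-2-[(1E,5Z)-6-(1,3-dioxolan-2-yl)-6-iodo-2-methylhexa-1,5-dien-1-yl]-4-methylidene-5-oxooxolan-3-yl]-2-oxoethyl 2-[(tert-butyldimethylsilyloxy)methyl]prop-2-enoate
Conditions: Dess–Martin periodinane, NaHCO3, CH2Cl2, 0 °C → rt
Reagents that add atoms: none
Why: Dess–Martin oxidation under buffered, non-basic conditions should give the α-acyloxy aldehyde without epimerising C8.

**Step 16**
Reactants: 21 (1S)-1-[(2R,3S)-2-[(1E,5Z)-6-(1,3-dioxolan-2-yl)-6-iodo-2-methylhexa-1,5-dien-1-yl]-4-methylidene-5-oxooxolan-3-yl]-2-oxoethyl 2-[(tert-butyldimethylsilyloxy)methyl]prop-2-enoate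
Product: 23 (3aS,4S,5S,6E,10E,11aR)-6-(1,3-dioxolan-2-yl)-5-hydroxy-10-methyl-3-methylidene-2-oxo-2,3,3a,4,5,8,9,11a-octahydrocyclodeca[b]furan-4-yl 2-[(tert-butyldimethylsilyloxy)methyl]prop-2-enoate, via alkenylchromium(III) dichloride 22 (not isolated)
Conditions: CrCl2 (10 equiv), NiCl2 (0.1 equiv), degassed DMSO, rt; 21 added over 12 h to 2 mM final concentration; aqueous work-up
Reagents that add atoms: none
Why: Nozaki–Hiyama–Kishi reaction: Ni(0) inserts into the C10–I bond, transmetalation gives the alkenylchromium(III) species 22 with retention of the Z geometry, C10 adds to the C9 aldehyde, and the chromium alkoxide is hydrolysed on work-up. The closest known reaction type is the intramolecular Ni/Cr-mediated alkenyl iodide–aldehyde coupling used to close medium and large carbocycles that already carry an α-methylene lactone. The ten-membered carbocycle closes in a 10-exo-trig mode, the C9=O bond being exocyclic to the new ring. C9 is the only new stereocentre and is controlled by the adjacent C8 acyloxy centre: C10 approaches anti to the C8–O bond in the ring-closing conformer that keeps H8 and the formyl hydrogen antiperiplanar and turns the carbonyl oxygen away from C7 and out of the ring, which should give the 9α (9S) alcohol, trans to the C8 ester. The step needs ring closure over oligomerisation, secured by slow addition at high dilution and by the trans-lactone and the Z-iodoalkene, which hold the two ends close, and chemoselectivity for the aldehyde over the lactone, the two acrylate units and the acetal, which is inherent to alkenylchromium reagents. The ring-cis C1=C10 geometry (C9 cis to C2, C14 trans to C2) follows from retention at the (Z)-iodide.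

**Step 17**
Reactants: 23 (3aS,4S,5S,6E,10E,11aR)-6-(1,3-dioxolan-2-yl)-5-hydroxy-10-methyl-3-methylidene-2-oxo-2,3,3a,4,5,8,9,11a-octahydrocyclodeca[b]furan-4-yl 2-[(tert-butyldimethylsilyloxy)methyl]prop-2-enoate
Product: 24 (3aS,4S,5S,6E,10E,11aR)-5-acetoxy-6-(1,3-dioxolan-2-yl)-10-methyl-3-methylidene-2-oxo-2,3,3a,4,5,8,9,11a-octahydrocyclodeca[b]furan-4-yl 2-[(tert-butyldimethylsilyloxy)methyl]prop-2-enoate
Conditions: Ac2O, pyridine, DMAP (cat.), CH2Cl2, 0 °C
Reagents that add atoms: acetic anhydride, CC(=O)OC(C)=O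
Why: DMAP-catalysed acetylation of the secondary allylic C9 alcohol proceeds with retention and is fast enough at 0 °C to outrun acyl migration.

**Step 18**
Reactants: 24 (3aS,4S,5S,6E,10E,11aR)-5-acetoxy-6-(1,3-dioxolan-2-yl)-10-methyl-3-methylidene-2-oxo-2,3,3a,4,5,8,9,11a-octahydrocyclodeca[b]furan-4-yl 2-[(tert-butyldimethylsilyloxy)methyl]prop-2-enoate
Product: 25 (3aS,4S,5S,6E,10E,11aR)-5-acetoxy-6-formyl-10-methyl-3-methylidene-2-oxo-2,3,3a,4,5,8,9,11a-octahydrocyclodeca[b]furan-4-yl 2-(hydroxymethyl)prop-2-enoate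
Conditions: AcOH/THF/H2O (3:1:1), rt → 40 °C
Reagents that add atoms: water, O
Why: Mild acid hydrolysis; aqueous acetic acid should cleave the primary TBS ether and hydrolyse the allylic dioxolane to the conjugated C14 aldehyde in one operation, while being too weak to ionise the acetate or the lactone or to trigger transannular cyclisation of the 1(10),4-diene.

**Compound list**
1 | geranyl acetate, (2E)-3,7-dimethylocta-2,6-dien-1-yl acetate | CC(C)=CCC/C(C)=C/COC(C)=O | starting material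
2 | ozonide, (2E)-5-(5,5-dimethyl-1,2,4-trioxolan-3-yl)-3-methylpent-2-en-1-yl acetate | CC1(C)OOC(CC/C(C)=C/COC(C)=O)O1 | intermediate
3 | (2E)-3-methyl-6-oxohex-2-en-1-yl acetate | O=CCC/C(C)=C/COC(C)=O | intermediate
4 | (2E,6E)-3-methyl-8-oxoocta-2,6-dien-1-yl acetate | O=C/C=C/CC/C(C)=C/COC(C)=O | intermediate
5 | (2E,6Z)-7-iodo-3-methyl-8-oxoocta-2,6-dien-1-yl acetate | O=C/C(I)=C/CC/C(C)=C/COC(C)=O | intermediate
6 | (2E,6Z)-7-(1,3-dioxolan-2-yl)-7-iodo-3-methylhepta-2,6-dien-1-yl acetate | O1CCOC1/C(I)=C/CC/C(C)=C/COC(C)=O | intermediate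
7 | (2E,6Z)-7-(1,3-dioxolan-2-yl)-7-iodo-3-methylhepta-2,6-dien-1-ol | O1CCOC1/C(I)=C/CC/C(C)=C/CO | intermediate
8 | (2E,6Z)-7-(1,3-dioxolan-2-yl)-7-iodo-3-methylhepta-2,6-dienal | O1CCOC1/C(I)=C/CC/C(C)=C/C=O | intermediate
9 | (3S,4E,8Z)-9-(1,3-dioxolan-2-yl)-9-iodo-5-methylnona-1,4,8-trien-3-ol | C=C[C@H](O)/C=C(\C)CC/C=C(\I)C1OCCO1 | intermediate
10 | 2-(bromomethyl)prop-2-enoic acid | C=C(CBr)C(=O)O | starting material
11 | (3S,4E,8Z)-9-(1,3-dioxolan-2-yl)-9-iodo-5-methylnona-1,4,8-trien-3-yl 2-(bromomethyl)prop-2-enoate | C=C[C@H](OC(=O)C(=C)CBr)/C=C(\C)CC/C=C(\I)C1OCCO1 | intermediate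
12 | (5R)-3-(bromomethyl)-5-[(1E,5Z)-6-(1,3-dioxolan-2-yl)-6-iodo-2-methylhexa-1,5-dien-1-yl]furan-2(5H)-one | BrCC1=C[C@@H](/C=C(\C)CC/C=C(\I)C2OCCO2)OC1=O | intermediate
13 | 2-[(4-methoxybenzyl)oxy]acetaldehyde | COc1ccc(COCC=O)cc1 | starting material
14 | allylzinc bromide, {[(5R)-5-[(1E,5Z)-6-(1,3-dioxolan-2-yl)-6-iodo-2-methylhexa-1,5-dien-1-yl]-2-oxo-2,5-dihydrofuran-3-yl]methyl}zinc bromide | Br[Zn]CC1=C[C@@H](/C=C(\C)CC/C=C(\I)C2OCCO2)OC1=O | intermediate
15 | (4R,5R)-5-[(1E,5Z)-6-(1,3-dioxolan-2-yl)-6-iodo-2-methylhexa-1,5-dien-1-yl]-4-[(1R)-1-hydroxy-2-(4-methoxybenzyloxy)ethyl]-3-methylideneoxolan-2-one (6,7-trans lactone, 8α-OH) | O[C@@H](COCc1ccc(OC)cc1)[C@H]1C(=C)C(=O)O[C@@H]1/C=C(\C)CC/C=C(\I)C2OCCO2 | intermediate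
16 | ethyl 2-(hydroxymethyl)prop-2-enoate | C=C(CO)C(=O)OCC | starting material
17 | ethyl 2-[(tert-butyldimethylsilyloxy)methyl]prop-2-enoate | C=C(CO[Si](C)(C)C(C)(C)C)C(=O)OCC | intermediate
18 | 2-[(tert-butyldimethylsilyloxy)methyl]prop-2-enoic acid | C=C(CO[Si](C)(C)C(C)(C)C)C(=O)O | intermediate
19 | (1S)-1-[(2R,3S)-2-[(1E,5Z)-6-(1,3-dioxolan-2-yl)-6-iodo-2-methylhexa-1,5-dien-1-yl]-4-methylidene-5-oxooxolan-3-yl]-2-(4-methoxybenzyloxy)ethyl 2-[(tert-butyldimethylsilyloxy)methyl]prop-2-enoate (8β ester) | C=C(CO[Si](C)(C)C(C)(C)C)C(=O)O[C@H](COCc1ccc(OC)cc1)[C@H]1C(=C)C(=O)O[C@@H]1/C=C(\C)CC/C=C(\I)C2OCCO2 | intermediate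
20 | (1S)-1-[(2R,3S)-2-[(1E,5Z)-6-(1,3-dioxolan-2-yl)-6-iodo-2-methylhexa-1,5-dien-1-yl]-4-methylidene-5-oxooxolan-3-yl]-2-hydroxyethyl 2-[(tert-butyldimethylsilyloxy)methyl]prop-2-enoate | C=C(CO[Si](C)(C)C(C)(C)C)C(=O)O[C@H](CO)[C@H]1C(=C)C(=O)O[C@@H]1/C=C(\C)CC/C=C(\I)C2OCCO2 | intermediate
21 | (1S)-1-[(2R,3S)-2-[(1E,5Z)-6-(1,3-dioxolan-2-yl)-6-iodo-2-methylhexa-1,5-dien-1-yl]-4-methylidene-5-oxooxolan-3-yl]-2-oxoethyl 2-[(tert-butyldimethylsilyloxy)methyl]prop-2-enoate | C=C(CO[Si](C)(C)C(C)(C)C)C(=O)O[C@H](C=O)[C@H]1C(=C)C(=O)O[C@@H]1/C=C(\C)CC/C=C(\I)C2OCCO2 | intermediate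
22 | alkenylchromium(III) dichloride derived from 21 (CrCl2 in place of iodine at C10, Z geometry retained) | C=C(CO[Si](C)(C)C(C)(C)C)C(=O)O[C@H](C=O)[C@H]1C(=C)C(=O)O[C@@H]1/C=C(\C)CC/C=C(\[Cr](Cl)Cl)C2OCCO2 | intermediate
23 | (3aS,4S,5S,6E,10E,11aR)-6-(1,3-dioxolan-2-yl)-5-hydroxy-10-methyl-3-methylidene-2-oxo-2,3,3a,4,5,8,9,11a-octahydrocyclodeca[b]furan-4-yl 2-[(tert-butyldimethylsilyloxy)methyl]prop-2-enoate (9α-OH) | C=C(CO[Si](C)(C)C(C)(C)C)C(=O)O[C@H]1[C@H]2C(=C)C(=O)O[C@@H]2/C=C(\C)CC/C=C(/C3OCCO3)[C@@H]1O | intermediate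
24 | (3aS,4S,5S,6E,10E,11aR)-5-acetoxy-6-(1,3-dioxolan-2-yl)-10-methyl-3-methylidene-2-oxo-2,3,3a,4,5,8,9,11a-octahydrocyclodeca[b]furan-4-yl 2-[(tert-butyldimethylsilyloxy)methyl]prop-2-enoate | C=C(CO[Si](C)(C)C(C)(C)C)C(=O)O[C@H]1[C@H]2C(=C)C(=O)O[C@@H]2/C=C(\C)CC/C=C(/C3OCCO3)[C@@H]1OC(C)=O | intermediate
25 | CNP0177123.1, (3aS,4S,5S,6E,10E,11aR)-5-acetoxy-6-formyl-10-methyl-3-methylidene-2-oxo-2,3,3a,4,5,8,9,11a-octahydrocyclodeca[b]furan-4-yl 2-(hydroxymethyl)prop-2-enoate | C=C(CO)C(=O)O[C@H]1[C@H]2C(=C)C(=O)O[C@@H]2/C=C(\C)CC/C=C(/C=O)[C@@H]1OC(C)=O | target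

**Step count and risks**
Total steps: 18. Longest linear sequence: 16 (steps 1–10 and 13–18, from geranyl acetate).

Steps most likely to fail:

Step 16 (ring closure). Intermolecular coupling may compete with closure of the ten-membered ring, and the alkenylchromium may add to the other face of the C9 aldehyde, because the acyclic preference and the ring constraints need not agree. Fallback, setting out from 21: C9 is then no longer fixed in the C–C bond formation but afterwards by SN2 inversion. The same closure, if it adds mainly to the other face, gives the 9β-alcohol (3aS,4S,5R,6E,10E,11aR)-6-(1,3-dioxolan-2-yl)-5-hydroxy-10-methyl-3-methylidene-2-oxo-2,3,3a,4,5,8,9,11a-octahydrocyclodeca[b]furan-4-yl 2-[(tert-butyldimethylsilyloxy)methyl]prop-2-enoate F1. This is treated with acetic acid, PPh3 and DIAD (toluene, 0 °C), a Mitsunobu displacement at the allylic C9 that installs the acetate with inversion. The route is rejoined at 24.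

Step 13 (Mitsunobu esterification at C8). The activated C8 alcohol may undergo E2 elimination towards C7, or substitution with retention through participation of the lactone carbonyl; the step also depends on the facial sense of step 10. Fallback, setting out from 15: C8 is set by reagent-controlled reduction instead of SN2 inversion. Dess–Martin oxidation gives the ketone (4S,5R)-5-[(1E,5Z)-6-(1,3-dioxolan-2-yl)-6-iodo-2-methylhexa-1,5-dien-1-yl]-4-[(4-methoxybenzyloxy)acetyl]-3-methylideneoxolan-2-one F2. Corey–Bakshi–Shibata reduction ((S)-Me-CBS, catecholborane, toluene, −78 °C) should give the 8β-alcohol (4R,5R)-5-[(1E,5Z)-6-(1,3-dioxolan-2-yl)-6-iodo-2-methylhexa-1,5-dien-1-yl]-4-[(1S)-1-hydroxy-2-(4-methoxybenzyloxy)ethyl]-3-methylideneoxolan-2-one F3. Carbodiimide esterification with 18 (DIC, DMAP, CH2Cl2, 0 °C, retention) rejoins the route at 19.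

Step 7 (asymmetric vinylation). The uncatalysed background addition of vinylzinc, promoted by residual magnesium salts, may erode the enantioselectivity. Fallback, setting out from 8: the stereocentre is obtained by resolution instead of asymmetric catalysis. Vinylmagnesium bromide (THF, −78 °C) gives the racemic alcohol rac-(4E,8Z)-9-(1,3-dioxolan-2-yl)-9-iodo-5-methylnona-1,4,8-trien-3-ol F4. Lipase-catalysed kinetic resolution (immobilised Candida antarctica lipase B, vinyl acetate, MTBE, 30 °C, run past half conversion) should acylate the R enantiomer to (3R,4E,8Z)-9-(1,3-dioxolan-2-yl)-9-iodo-5-methylnona-1,4,8-trien-3-yl acetate F5 and leave the S alcohol. The route is rejoined at 9.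

**Further compounds**
F1 | step 16 | (3aS,4S,5R,6E,10E,11aR)-6-(1,3-dioxolan-2-yl)-5-hydroxy-10-methyl-3-methylidene-2-oxo-2,3,3a,4,5,8,9,11a-octahydrocyclodeca[b]furan-4-yl 2-[(tert-butyldimethylsilyloxy)methyl]prop-2-enoate | C=C(CO[Si](C)(C)C(C)(C)C)C(=O)O[C@H]1[C@H]2C(=C)C(=O)O[C@@H]2/C=C(\C)CC/C=C(/C3OCCO3)[C@H]1O
F2 | step 13 | (4S,5R)-5-[(1E,5Z)-6-(1,3-dioxolan-2-yl)-6-iodo-2-methylhexa-1,5-dien-1-yl]-4-[(4-methoxybenzyloxy)acetyl]-3-methylideneoxolan-2-one | O=C(COCc1ccc(OC)cc1)[C@H]1C(=C)C(=O)O[C@@H]1/C=C(\C)CC/C=C(\I)C2OCCO2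
F3 | step 13 | (4R,5R)-5-[(1E,5Z)-6-(1,3-dioxolan-2-yl)-6-iodo-2-methylhexa-1,5-dien-1-yl]-4-[(1S)-1-hydroxy-2-(4-methoxybenzyloxy)ethyl]-3-methylideneoxolan-2-one | O[C@H](COCc1ccc(OC)cc1)[C@H]1C(=C)C(=O)O[C@@H]1/C=C(\C)CC/C=C(\I)C2OCCO2
F4 | step 7 | rac-(4E,8Z)-9-(1,3-dioxolan-2-yl)-9-iodo-5-methylnona-1,4,8-trien-3-ol | C=CC(O)/C=C(\C)CC/C=C(\I)C1OCCO1
F5 | step 7 | (3R,4E,8Z)-9-(1,3-dioxolan-2-yl)-9-iodo-5-methylnona-1,4,8-trien-3-yl acetate | C=C[C@@H](OC(C)=O)/C=C(\C)CC/C=C(\I)C1OCCO1
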